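## Retrosynthetic overview

1. Target 9 ⇒ ketal alcohol 8: the enone carbonyl is unmasked last from its dimethyl ketal, with no stereochemical change.
2. 8 ⇒ racemic ketone 6: the cis C4–OH / C5 side-chain pair is set in one operation by a dynamic kinetic hydrogenation of the ketone (proposed new substrate class).
3. 6 ⇒ quinone monoketal 2 + geranylgeranyl bromide 4: hydride conjugate addition and C-alkylation of the resulting enolate; 4 comes from geranylgeraniol 3.
4. 2 ⇒ phenol 1: the strategic bond is a C–O bond. Oxidative dearomatisation in MeOH forges the ketal C–O bond that later becomes the C1 carbonyl and makes the two ring oxygens chemically different.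
5. Rings: the single carbocycle is taken intact from the arene of 1; no ring is built.

Assumption: all-E geranylgeraniol is bought as such, and the catalyst hand in step 4 is assigned by analogy with 2,4,4-trimethylcyclohex-2-enone, to be confirmed on 8 (Mosher esters), with the mirror-image complex used otherwise.

Note: GG = (2E,6E,10E)-3,7,11,15-tetramethylhexadeca-2,6,10,14-tetraen-1-yl. In 2–8 the ring is numbered C1 = carbonyl/carbinol carbon (target C4), C6 = target C5, C4 = ketal carbon (target C1).

## Route

Step 1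
Reactants: 1 4-methoxy-2-methylphenol
Product: 2 4,4-dimethoxy-2-methylcyclohexa-2,5-dien-1-one
Conditions: PhI(OAc)2 (1.1 equiv), MeOH, 0 °C to rt
Reagents that add atoms: methanol, CO
Why: Iodine(III) oxidative dearomatisation, in which MeOH attacks the para (OMe-bearing) carbon of the activated phenol and forms the new ketal C–O bond of the quinone monoketal; no stereocentre is formed.

Step 2
Reactants: 3 (2E,6E,10E)-geranylgeraniol
Product: 4 (2E,6E,10E)-geranylgeranyl bromide
Conditions: PBr3 (0.4 equiv), Et2O, −10 °C, dark; used crude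
Reagents that add atoms: phosphorus tribromide, BrP(Br)Br
Why: Standard PBr3 bromination, an SN2 displacement of the primary allylic alcohol via its phosphite at low temperature, which leaves the 2E double bond in place.

Step 3
Reactants: 2 4,4-dimethoxy-2-methylcyclohexa-2,5-dien-1-one; 4 (2E,6E,10E)-geranylgeranyl bromide
Product: 6 (±)-4,4-dimethoxy-2-methyl-6-GG-cyclohex-2-en-1-one, via lithium enolate 5 (not isolated)
Conditions: L-Selectride (1.05 equiv), THF, −78 °C; then 4 (1.2 equiv), DMPU, −78 to −20 °C; pH 7 work-up, Et3N-washed silica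
Reagents that add atoms: none
Why: Reductive alkylation, in which the bulky borohydride adds hydride 1,4 to C5 of the unsubstituted enone (the 2-methyl enone is less electrophilic) and the regiodefined enolate 5 is C-alkylated by the allylic bromide at C6; the new centre is left racemic because step 4 resolves it dynamically.

Step 4
Reactants: 6 (±)-4,4-dimethoxy-2-methyl-6-GG-cyclohex-2-en-1-one
Product: 8 (1S,6S)-4,4-dimethoxy-2-methyl-6-GG-cyclohex-2-en-1-ol, via potassium enolate 7 (not isolated)
Conditions: H2 (8 atm), trans-RuCl2[(R)-tolbinap][(S,S)-dpen] (0.5 mol%), t-BuOK (10 mol%), i-PrOH, 25 °C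
Reagents that add atoms: none
Why: Proposed new method: Ru(II)–diphosphine/diamine hydrogenation with dynamic kinetic resolution, not yet shown on an α′-stereolabile cross-conjugated 2-methylcyclohex-2-enone bearing a polyene chain, in which t-BuOK interconverts (R)- and (S)-6 through achiral enolate 7 faster than the outer-sphere Ru–H/N–H hydride transfer consumes the matched (6S) ketone, hydride arriving on the C=O face anti to the C6 side chain to give the cis (1S,6S) alcohol while all C=C bonds stay untouched; the closest known reactions are the Noyori dynamic kinetic hydrogenation of 2-alkylcyclohexanones to cis alcohols and the C=O-selective asymmetric hydrogenation of 2-methylcyclohexenones.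

Step 5
Reactants: 8 (1S,6S)-4,4-dimethoxy-2-methyl-6-GG-cyclohex-2-en-1-ol
Product: 9 (4S,5S)-4-hydroxy-3-methyl-5-GG-cyclohex-2-en-1-one (target CNP0277821.1)
Conditions: PPTS (10 mol%), acetone/H2O 10:1, rt
Reagents that add atoms: water, O
Why: Acid-catalysed ketal hydrolysis through the conjugated oxocarbenium ion releases the enone carbonyl under conditions too mild to ionise the allylic alcohol or cyclise the polyene, and neither stereocentre is α to the new carbonyl, so both are kept.

## Compound list

1 | 4-methoxy-2-methylphenol | COc1ccc(O)c(C)c1 | starting material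
2 | 4,4-dimethoxy-2-methylcyclohexa-2,5-dien-1-one | COC1(OC)C=CC(=O)C(C)=C1 | intermediate
3 | (2E,6E,10E)-geranylgeraniol | CC(C)=CCC/C(C)=C/CC/C(C)=C/CC/C(C)=C/CO | starting material
4 | (2E,6E,10E)-geranylgeranyl bromide | CC(C)=CCC/C(C)=C/CC/C(C)=C/CC/C(C)=C/CBr | intermediate
5 | lithium 4,4-dimethoxy-6-methylcyclohexa-1,5-dien-1-olate | [Li+].[O-]C1=CCC(OC)(OC)C=C1C | intermediate (not isolated)
6 | (±)-4,4-dimethoxy-2-methyl-6-GG-cyclohex-2-en-1-one | CC(C)=CCC/C(C)=C/CC/C(C)=C/CC/C(C)=C/CC1CC(OC)(OC)C=C(C)C1=O | intermediate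
7 | potassium 4,4-dimethoxy-6-methyl-2-GG-cyclohexa-1,5-dien-1-olate | CC(C)=CCC/C(C)=C/CC/C(C)=C/CC/C(C)=C/CC1=C([O-])C(C)=CC(OC)(OC)C1.[K+] | intermediate (not isolated)
8 | (1S,6S)-4,4-dimethoxy-2-methyl-6-GG-cyclohex-2-en-1-ol | CC(C)=CCC/C(C)=C/CC/C(C)=C/CC/C(C)=C/C[C@H]1CC(OC)(OC)C=C(C)[C@H]1O | intermediate
9 | (4S,5S)-4-hydroxy-3-methyl-5-GG-cyclohex-2-en-1-one | CC(C)=CCC/C(C)=C/CC/C(C)=C/CC/C(C)=C/C[C@H]1CC(=O)C=C(C)[C@H]1O | target

## Step count and risks

Total step count: 5. Longest linear sequence: 4 steps (1 → 2 → 6 → 8 → 9; steps 1, 3, 4, 5).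

Steps most likely to fail:

Step 3 (reductive alkylation). The hydride may add 1,2 or to the methyl-bearing enone, and the borane-complexed enolate may alkylate sluggishly. The fallback sets out from 2 and comes back at enolate 5. The disubstituted C5=C6 bond of 2 is hydrogenated selectively (H2 1 atm, RhCl(PPh3)3, benzene) to 4,4-dimethoxy-2-methylcyclohex-2-en-1-one F1. F1 has only one enolisable position, so LDA (THF, −78 °C) gives 5 cleanly, and 5 is alkylated with 4/DMPU to 6 as before.

Step 4 (proposed new step). Racemisation of 6 may be too slow relative to hydrogenation, or the cis and enantioface preferences may be mismatched. The fallback uses known chemistry, sets out from 6 and comes back at 8. L-Selectride (THF, −78 °C) reduces 6 1,2 from the face opposite the side chain to the racemic cis alcohol (±)-cis-4,4-dimethoxy-2-methyl-6-GG-cyclohex-2-en-1-ol F2. Lipase kinetic resolution (Amano PS, vinyl acetate, MTBE, 30 °C) acylates the (1S) enantiomer, as predicted by Kazlauskas' rule with the C6 side as the large group, giving (1S,6S)-4,4-dimethoxy-2-methyl-6-GG-cyclohex-2-en-1-yl acetate F3. F3 is separated from the unreacted antipode and methanolysed (K2CO3, MeOH, 0 °C) to 8.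

Step 5 (ketal hydrolysis). Under acid, 8 can lose MeOH and water and aromatise to the anisole, or the γ-hydroxy enone can dehydrate. The fallback sets out from 8 and comes back at 9. The alcohol is silylated (TBSCl, imidazole, DMF) to the TBS ether of 8, F4. The ketal is then cleaved on oxalic acid/wet silica in CH2Cl2 to (4S,5S)-4-(tert-butyldimethylsilyloxy)-3-methyl-5-GG-cyclohex-2-en-1-one F5. HF·pyridine (THF, 0 °C) then frees 9.

Further compounds

F1 | step 3 | 4,4-dimethoxy-2-methylcyclohex-2-en-1-one | COC1(OC)CCC(=O)C(C)=C1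
F2 | step 4 | (±)-cis-4,4-dimethoxy-2-methyl-6-GG-cyclohex-2-en-1-ol (1S,6S and 1R,6R, 1:1) | CC(C)=CCC/C(C)=C/CC/C(C)=C/CC/C(C)=C/C[C@H]1CC(OC)(OC)C=C(C)[C@H]1O.CC(C)=CCC/C(C)=C/CC/C(C)=C/CC/C(C)=C/C[C@@H]1CC(OC)(OC)C=C(C)[C@@H]1O
F3 | step 4 | (1S,6S)-4,4-dimethoxy-2-methyl-6-GG-cyclohex-2-en-1-yl acetate | CC(C)=CCC/C(C)=C/CC/C(C)=C/CC/C(C)=C/C[C@H]1CC(OC)(OC)C=C(C)[C@H]1OC(C)=O
F4 | step 5 | tert-butyl{[(1S,6S)-4,4-dimethoxy-2-methyl-6-GG-cyclohex-2-en-1-yl]oxy}dimethylsilane | CC(C)=CCC/C(C)=C/CC/C(C)=C/CC/C(C)=C/C[C@H]1CC(OC)(OC)C=C(C)[C@H]1O[Si](C)(C)C(C)(C)C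
F5 | step 5 | (4S,5S)-4-(tert-butyldimethylsilyloxy)-3-methyl-5-GG-cyclohex-2-en-1-one | CC(C)=CCC/C(C)=C/CC/C(C)=C/CC/C(C)=C/C[C@H]1CC(=O)C=C(C)[C@H]1O[Si](C)(C)C(C)(C)C
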